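The ratio of the last two zeta readings, 36.3% over 35.0%, was where I started, because it showed the target falling, though by only 1.3 percentage points against a scatter of 0.3 points.

in all of them: substrate 0.37 M
- delta: coupling partner 0.75 equiv; temperature 55 °C; run made earlier
- zeta: coupling partner 3 equiv; temperature 90 °C; run made earlier
- south: coupling partner 1.50 equiv; temperature 60 °C; time 8.0 min
- north-west: coupling partner 1.50 equiv; temperature 120 °C; time 8.0 min
- south-east: coupling partner 1.50 equiv; temperature 90 °C; time 8.0 min
- south-west: coupling partner 1.50 equiv; at 120 °C until 6.0 min, from then on at 60 °C; time 8.0 min

| delta: time / min | delta: target / % | zeta: time / min | zeta: target / % |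
|---|---|---|---|
| 1.33 | 0.7 | 0.500 | 23.2 |
| 3.00 | 1.0 | 1.00 | 33.7 |
| 6.00 | 3.4 | 2.00 | 36.3 |
| 10.0 | 5.4 | 2.50 | 35.0 |

(scatter of a reading: 0.3 percentage points)

- the numbers in the tables scatter with a standard deviation of 0.3 points

- the flask with the highest amount of target, in percent of the substrate charged ("all alike" if they lie within 1.5 percentage points) (south / north-west / south-east / south-west / all alike)
- final target, as a percentage of the substrate charged, in south
- final target, as a percentage of the substrate charged, in north-west
- final target, as a percentage of the substrate charged, in south-east
- final target, as a percentage of the substrate charged, in south-west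

I read three rungs of time from these runs. The fastest was the zeta rise, taking its highest reading as the plateau:

rise time = 0.309 min

Next came the zeta fall. I assumed that the target decays by a pseudo-first-order loss proportional to the equivalents of coupling partner, so that y(t) = y(t₀)·exp(−f·(t − t₀)), which is the closed form of that one rate:

f in zeta = 0.0729 /min, a lifetime of 13.7 min

Rise and fall were therefore well apart in zeta, so the target there first climbed and then slowly drained. The slowest rung was delta, colder and with less coupling partner, where the charge would take 185 min at its average pace.

For 1.50 equiv I scaled the loss and called the result the fall constant: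

f = 0.0365 /min

I then carried the zeta plateau from 2.00 min to 8.0 min, once halved with the coupling partner and once unchanged:

south-east between 14.6% and 29.2%

Doubling delta and shortening it to 8.0 min gave about 8.64% for south, a figure that took no account of the step from 55 °C to 60 °C. So my own reckoning leaned towards south-east over south, but not securely, and since I reckoned no figure for north-west or south-west, it named no highest flask.

The forecast differed. It named south, with 12% there, 8% in south-east, 0.1% in north-west and 0.1% in south-west, where “cooling leaves nothing to rescue”.

The flask named south-east: south-east gave 19.7%, against 11.6% in south, 5.12% in north-west and 7.03% in south-west.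

    coupling partner + intermediate ⇌ target (K = 0.850 /M, k = 0.130 /M/s, Ea = 53.0 kJ/mol, ΔH = −2.00 kJ/mol)
    target → over-reaction product A (k = 1.80 × 10⁻⁵ /s, Ea = 125 kJ/mol)
    substrate → intermediate (k = 0.0280 /s, Ea = 111 kJ/mol)
    coupling partner + target → over-reaction product B (k = 0.00380 /M/s, Ea = 89.0 kJ/mol)
    (constants at 90 °C)

In south-east the target stood at 23.3% at 4.00 min, and at 8.00 min intermediate held 64.1% of the substrate charged. Running the fall constant from that half-time reading gave me:

20.1% at 8.00 min, beside 19.7%

Carried on to 80.0 min in the same flask, it gave 1.42%, but the flask held 5.08%, with coupling partner at 26.0% of its charge.

The numbers in the tables are calculated from invented constants; scatter was added.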